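**Retrosynthetic overview** (eudesmane-type numbering: ring A = C1–C5 + C10, ring B = C5–C10; C10 carries the angular methyl, C4 the CH2O carbon C15, C7 the acrylate carbon C11)
1. Late disconnections: the C15–O ester (Mitsunobu with p-coumaric acid); C3=C4–C15H2OH from a C4 ketone (enol triflate, Stille hydroxymethylation); the acrylate from C7–CH2OH via aldehyde, alkyne and Pd-catalysed hydromethoxycarbonylation.
2. Key disconnection: C6–C7 and C5–C10 together, by a catalytic enantioselective type 1 intramolecular Diels–Alder reaction of the acyclic trienone 11 (vinyl ketone C6=C5–C4=O, diene C7=C8–C9=C10); rings A and B form in the same step, ring B as the [4+2] ring and ring A through the C1–C3 tether.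
3. Enabling feature: in ring B the two-carbon edge C5–C6 faces the four-carbon arc C7–C10; C4, next to C5, is sp2 in the target and can be a ketone that activates the dienophile and later makes C5 epimerisable; C1–C3 of ring A tie C10 to C4.
4. Stereochemical plan: the tether sits on the Z (inside) position of the diene, which forces cis fusion and sets C7 and C10 correctly; base then turns the cis into the trans ring fusion.
5. Trienone 11 comes from a (Z)-alkenyl iodide (carbocupration of propyne) and an (E)-alkenylboronate (Suzuki–Miyaura), then vinyl Grignard addition and oxidation.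

Key step: step 7

Assumption: step 7 is written for the catalyst enantiomer that leaves the Re face at C2 of the vinyl ketone open; either enantiomer can be made from the corresponding α,α-diphenylprolinol.

**Step 1**
Reactants: 1 2-(3-chloropropyl)-1,3-dioxolane; 2 propyne
Product: 5 2-[(4Z)-5-iodo-4-methylpent-4-en-1-yl]-1,3-dioxolane, via Grignard reagent 3 (not isolated), via (Z)-alkenylcopper species 4 (not isolated)
Conditions: Mg, THF, 50 °C; CuBr·SMe2, Et2O–Me2S, −45 °C; propyne, −25 °C; I2, THF, −60 → 0 °C
Reagents that add atoms: iodine, II; magnesium (in 3), [Mg]; CuBr·SMe2 (copper in 4), Br[Cu].CSC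
Why: Carbocupration of a terminal alkyne by an alkylcopper–magnesium halide reagent is a syn addition that puts the alkyl group on the internal carbon, so the tether should end cis to copper and, after iodinolysis with retention, cis to iodine (4Z).

**Step 2**
Reactants: 6 benzyl prop-2-yn-1-yl ether
Product: 7 2-[(1E)-3-(benzyloxy)prop-1-en-1-yl]-4,4,5,5-tetramethyl-1,3,2-dioxaborolane
Conditions: pinacolborane, Cp2Zr(H)Cl (5 mol%), Et3N (10 mol%), neat, 60 °C
Reagents that add atoms: pinacolborane, CC1(C)OBOC1(C)C
Why: Zirconocene-hydride-catalysed hydroboration of a terminal alkyne is a syn, terminal-selective addition and should give the (E)-alkenylboronate only.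

**Step 3**
Reactants: 5 2-[(4Z)-5-iodo-4-methylpent-4-en-1-yl]-1,3-dioxolane; 7 2-[(1E)-3-(benzyloxy)prop-1-en-1-yl]-4,4,5,5-tetramethyl-1,3,2-dioxaborolane
Product: 8 2-[(4Z,6E)-8-(benzyloxy)-4-methylocta-4,6-dien-1-yl]-1,3-dioxolane
Conditions: Pd(dppf)Cl2 (5 mol%), K3PO4, THF–H2O, 50 °C
Reagents that add atoms: none
Why: Suzuki–Miyaura coupling of an alkenyl iodide with an alkenylboronate proceeds with retention at both partners, so the (4Z,6E)-diene should form without touching the acetal or the benzyl ether.

**Step 4**
Reactants: 8 2-[(4Z,6E)-8-(benzyloxy)-4-methylocta-4,6-dien-1-yl]-1,3-dioxolane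
Product: 9 (5Z,7E)-9-(benzyloxy)-5-methylnona-5,7-dienal
Conditions: PPTS, acetone–H2O, 60 °C
Reagents that add atoms: water, O
Why: Mild acid-catalysed acetal hydrolysis frees the aldehyde, and the weakly acidic medium should leave the dienyl benzyl ether and the diene geometry alone.

**Step 5**
Reactants: 9 (5Z,7E)-9-(benzyloxy)-5-methylnona-5,7-dienal
Product: 10 (7Z,9E)-11-(benzyloxy)-7-methylundeca-1,7,9-trien-3-ol (racemic)
Conditions: CH2=CHMgBr, THF, −78 → 0 °C; then H2O
Reagents that add atoms: vinylmagnesium bromide, C=C[Mg]Br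
Why: Grignard 1,2-addition to the aldehyde gives the allylic alcohol as a racemate, which is of no consequence because this carbon becomes the ketone in the next step.

**Step 6**
Reactants: 10 (7Z,9E)-11-(benzyloxy)-7-methylundeca-1,7,9-trien-3-ol
Product: 11 (7Z,9E)-11-(benzyloxy)-7-methylundeca-1,7,9-trien-3-one
Conditions: DMP, NaHCO3, CH2Cl2, 0 °C; used at once
Reagents that add atoms: none
Why: Dess–Martin oxidation of a secondary allylic alcohol is fast under buffered, non-basic conditions and should deliver the sensitive vinyl ketone without conjugate addition or diene isomerisation.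

**Step 7**
Reactants: 11 (7Z,9E)-11-(benzyloxy)-7-methylundeca-1,7,9-trien-3-one
Product: 12 (4aR,7S,8aS)-7-[(benzyloxy)methyl]-4a-methyl-3,4,4a,7,8,8a-hexahydronaphthalen-1(2H)-one (cis-fused; CH2OBn cis to the angular methyl)
Conditions: the enantiomer of 3,3-diphenyl-1-(o-tolyl)tetrahydro-1H,3H-pyrrolo[1,2-c][1,3,2]oxazaborole (20 mol%) that gives ketone 12, HNTf2 (17 mol%), CH2Cl2, −78 → −40 °C
Reagents that add atoms: none
Why: Proposed new method: the N-protonated oxazaborolidine binds the only carbonyl group of 11, lowers the LUMO of the vinyl ketone and blocks one of its faces, and an asynchronous concerted type 1 intramolecular Diels–Alder reaction follows in which the bond from the enone β-carbon C1 to the unhindered diene terminus C10 runs ahead of the bond from C2 to the fully substituted terminus C7 (trienone numbering); the closest known reaction types are the Lewis-acid-promoted cycloadditions of (7Z)-deca-1,7,9-trien-3-ones to cis-fused octalones and the enantioselective Diels–Alder reactions of simple vinyl ketones and of trienals under cationic oxazaborolidine catalysis, which have not been joined on a tether-bound vinyl ketone that builds a quaternary centre. Ring B (the cyclohexene) closes as the [4π+2π] ring, suprafacial on both components, and ring A (the cyclohexanone) closes at the same time through the C2–C7 bond as the six-membered ring spanned by the three-methylene tether and the carbonyl carbon, with the carbonyl group exo to the diene. The CH that carries CH2OBn is set relative to the quaternary carbon by the diene geometry (methyl and CH2OBn are both outside groups of the 7Z,9E-diene and end cis, as the target needs), the ring-fusion CH can only come out cis because a tether on the inside position of the diene reaches the α-carbon of the enone in the exo mode alone, and the absolute configuration of the quaternary carbon follows from the enone face left open by the catalyst (Re at C2). The step therefore needs one fusion mode and one enantioface: the first is secured by the Z attachment of the tether in the substrate, the second by the catalyst, helped by the expected absence of an uncatalysed background reaction at −78 °C for this hindered diene. The cis ring fusion is not that of the target, but this CH lies next to the ketone and is corrected in step 8.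

**Step 8**
Reactants: 12 (4aR,7S,8aS)-7-[(benzyloxy)methyl]-4a-methyl-3,4,4a,7,8,8a-hexahydronaphthalen-1(2H)-one
Product: 14 (4aR,7R,8aR)-7-(hydroxymethyl)-4a-methyloctahydronaphthalen-1(2H)-one (trans-fused), via cis-fused keto alcohol 13 (not isolated)
Conditions: H2 (1 atm), Pd/C, EtOAc–MeOH, rt; filter; then NaOMe, MeOH, rt
Reagents that add atoms: none
Why: Heterogeneous hydrogenation saturates the ring alkene and cleaves the benzyl ether without creating a stereocentre, and methoxide then equilibrates the ring-fusion CH next to the ketone through the enolate to the more stable trans-decalone, in which the angular methyl is the only axial substituent (thermodynamic control, as in the base epimerisation of cis-fused 1-decalones and 4-oxo-5β-steroids).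

**Step 9**
Reactants: 14 (4aR,7R,8aR)-7-(hydroxymethyl)-4a-methyloctahydronaphthalen-1(2H)-one
Product: 15 (2R,4aR,8aR)-4a-methyl-8-oxodecahydronaphthalene-2-carbaldehyde
Conditions: DMP, CH2Cl2, 0 °C → rt
Reagents that add atoms: none
Why: Dess–Martin oxidation of the primary alcohol stops at the aldehyde and, being non-basic, should not disturb the equatorial configuration of the carbon that carries it.

**Step 10**
Reactants: 15 (2R,4aR,8aR)-4a-methyl-8-oxodecahydronaphthalene-2-carbaldehyde
Product: 16 (4aR,7R,8aR)-7-ethynyl-4a-methyloctahydronaphthalen-1(2H)-one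
Conditions: dimethyl (1-diazo-2-oxopropyl)phosphonate, K2CO3, MeOH, 0 °C → rt
Reagents that add atoms: dimethyl (1-diazo-2-oxopropyl)phosphonate (Ohira–Bestmann reagent), CC(=O)C(=[N+]=[N-])P(=O)(OC)OC
Why: The Ohira–Bestmann variant of the Seyferth–Gilbert homologation converts the aldehyde into the terminal alkyne under conditions mild enough to spare the less electrophilic ketone, and the equatorial aldehyde is in any case the favoured epimer under the carbonate base.

**Step 11**
Reactants: 16 (4aR,7R,8aR)-7-ethynyl-4a-methyloctahydronaphthalen-1(2H)-one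
Product: 17 methyl 2-[(2R,4aR,8aR)-4a-methyl-8-oxodecahydronaphthalen-2-yl]prop-2-enoate
Conditions: Pd(OAc)2 (2 mol%), 2-(diphenylphosphino)pyridine, CH3SO3H (cat.), CO (10 bar), MeOH, 50 °C; aqueous acid work-up
Reagents that add atoms: carbon monoxide, [C-]#[O+]; methanol, CO
Why: Palladium-catalysed hydromethoxycarbonylation of a terminal alkyne with a pyridylphosphine ligand and a sulfonic acid adds H and CO2Me in the branched sense and so should give the 2-substituted acrylate directly without touching the stereocentres.

**Step 12**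
Reactants: 17 methyl 2-[(2R,4aR,8aR)-4a-methyl-8-oxodecahydronaphthalen-2-yl]prop-2-enoate
Product: 18 methyl 2-[(2R,4aS,8aR)-4a-methyl-8-{[(trifluoromethyl)sulfonyl]oxy}-1,2,3,4,4a,5,6,8a-octahydronaphthalen-2-yl]prop-2-enoate
Conditions: PhNTf2, THF, −78 °C; KN(SiMe3)2 added slowly
Reagents that add atoms: N-phenylbis(trifluoromethanesulfonimide), FC(F)(F)S(=O)(=O)N(c1ccccc1)S(=O)(=O)C(F)(F)F
Why: Kinetic deprotonation of the trans-decalone by the hindered amide takes a CH2 proton and not the ring-fusion methine, and the enolate is trapped at once by the PhNTf2 already in the flask (enol triflate formation), which should keep it from adding to the acrylate.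

**Step 13**
Reactants: 18 methyl 2-[(2R,4aS,8aR)-4a-methyl-8-{[(trifluoromethyl)sulfonyl]oxy}-1,2,3,4,4a,5,6,8a-octahydronaphthalen-2-yl]prop-2-enoate
Product: 19 methyl 2-[(2R,4aR,8aR)-8-(hydroxymethyl)-4a-methyl-1,2,3,4,4a,5,6,8a-octahydronaphthalen-2-yl]prop-2-enoate
Conditions: Bu3SnCH2OH, Pd(PPh3)4 (10 mol%), LiCl, 1,4-dioxane, 95 °C
Reagents that add atoms: (tributylstannyl)methanol, CCCC[Sn](CCCC)(CCCC)CO
Why: Stille coupling of the alkenyl triflate with (tributylstannyl)methanol in the presence of LiCl transfers the hydroxymethyl group selectively and installs the allylic alcohol with the double bond fixed in its ring position.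

**Step 14**
Reactants: 19 methyl 2-[(2R,4aR,8aR)-8-(hydroxymethyl)-4a-methyl-1,2,3,4,4a,5,6,8a-octahydronaphthalen-2-yl]prop-2-enoate; 20 (2E)-3-(4-hydroxyphenyl)prop-2-enoic acid (p-coumaric acid)
Product: 21 methyl 2-[(2R,4aR,8aR)-8-({[(2E)-3-(4-hydroxyphenyl)prop-2-enoyl]oxy}methyl)-4a-methyl-1,2,3,4,4a,5,6,8a-octahydronaphthalen-2-yl]prop-2-enoate (CNP0161949.1)
Conditions: PPh3, DIAD, THF, 0 °C → rt
Reagents that add atoms: none
Why: In the Mitsunobu esterification the alkoxyphosphonium ion of the primary allylic alcohol is displaced by the carboxylate, which is far more acidic than the phenol and should react chemoselectively, so the phenol needs no protection and the (E)-cinnamate geometry is kept.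

**Compound list**
1 | 2-(3-chloropropyl)-1,3-dioxolane | ClCCCC1OCCO1 | starting material
2 | propyne | CC#C | starting material
3 | [3-(1,3-dioxolan-2-yl)propyl]magnesium chloride | Cl[Mg]CCCC1OCCO1 | intermediate
4 | [(1Z)-5-(1,3-dioxolan-2-yl)-2-methylpent-1-en-1-yl]copper (as its MgBrCl complex) | [Cu]/C=C(C)\CCCC1OCCO1 | intermediate
5 | 2-[(4Z)-5-iodo-4-methylpent-4-en-1-yl]-1,3-dioxolane | I/C=C(C)\CCCC1OCCO1 | intermediate
6 | benzyl prop-2-yn-1-yl ether | C#CCOCc1ccccc1 | starting material
7 | 2-[(1E)-3-(benzyloxy)prop-1-en-1-yl]-4,4,5,5-tetramethyl-1,3,2-dioxaborolane | CC1(C)OB(/C=C/COCc2ccccc2)OC1(C)C | intermediate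
8 | 2-[(4Z,6E)-8-(benzyloxy)-4-methylocta-4,6-dien-1-yl]-1,3-dioxolane | O1CCOC1CCC/C(C)=C\C=C\COCc1ccccc1 | intermediate
9 | (5Z,7E)-9-(benzyloxy)-5-methylnona-5,7-dienal | O=CCCC/C(C)=C\C=C\COCc1ccccc1 | intermediate
10 | (7Z,9E)-11-(benzyloxy)-7-methylundeca-1,7,9-trien-3-ol (racemic) | C=CC(O)CCC/C(C)=C\C=C\COCc1ccccc1 | intermediate
11 | (7Z,9E)-11-(benzyloxy)-7-methylundeca-1,7,9-trien-3-one | C=CC(=O)CCC/C(C)=C\C=C\COCc1ccccc1 | intermediate
12 | (4aR,7S,8aS)-7-[(benzyloxy)methyl]-4a-methyl-3,4,4a,7,8,8a-hexahydronaphthalen-1(2H)-one | c1ccccc1COC[C@@H]1C=C[C@@]2(C)CCCC(=O)[C@H]2C1 | intermediate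
13 | (4aR,7R,8aS)-7-(hydroxymethyl)-4a-methyloctahydronaphthalen-1(2H)-one (cis-fused) | OC[C@@H]1CC[C@@]2(C)CCCC(=O)[C@H]2C1 | intermediate
14 | (4aR,7R,8aR)-7-(hydroxymethyl)-4a-methyloctahydronaphthalen-1(2H)-one (trans-fused) | OC[C@@H]1CC[C@@]2(C)CCCC(=O)[C@@H]2C1 | intermediate
15 | (2R,4aR,8aR)-4a-methyl-8-oxodecahydronaphthalene-2-carbaldehyde | O=C[C@@H]1CC[C@@]2(C)CCCC(=O)[C@@H]2C1 | intermediate
16 | (4aR,7R,8aR)-7-ethynyl-4a-methyloctahydronaphthalen-1(2H)-one | C#C[C@@H]1CC[C@@]2(C)CCCC(=O)[C@@H]2C1 | intermediate
17 | methyl 2-[(2R,4aR,8aR)-4a-methyl-8-oxodecahydronaphthalen-2-yl]prop-2-enoate | C=C(C(=O)OC)[C@@H]1CC[C@@]2(C)CCCC(=O)[C@@H]2C1 | intermediate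
18 | methyl 2-[(2R,4aS,8aR)-4a-methyl-8-{[(trifluoromethyl)sulfonyl]oxy}-1,2,3,4,4a,5,6,8a-octahydronaphthalen-2-yl]prop-2-enoate | C=C(C(=O)OC)[C@@H]1CC[C@@]2(C)CCC=C(OS(=O)(=O)C(F)(F)F)[C@@H]2C1 | intermediate
19 | methyl 2-[(2R,4aR,8aR)-8-(hydroxymethyl)-4a-methyl-1,2,3,4,4a,5,6,8a-octahydronaphthalen-2-yl]prop-2-enoate | C=C(C(=O)OC)[C@@H]1CC[C@@]2(C)CCC=C(CO)[C@@H]2C1 | intermediate
20 | (2E)-3-(4-hydroxyphenyl)prop-2-enoic acid (p-coumaric acid) | O=C(O)/C=C/c1ccc(O)cc1 | starting material
21 | methyl 2-[(2R,4aR,8aR)-8-({[(2E)-3-(4-hydroxyphenyl)prop-2-enoyl]oxy}methyl)-4a-methyl-1,2,3,4,4a,5,6,8a-octahydronaphthalen-2-yl]prop-2-enoate | C=C(C(=O)OC)[C@@H]1CC[C@@]2(C)CCC=C(COC(=O)/C=C/c3ccc(O)cc3)[C@@H]2C1 | target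

**Step count**
Total: 14 steps. Longest linear sequence: 13 steps (1, 3–14); step 2 is a one-step side branch.

**Steps most likely to fail**

Step 7. What may go wrong: insufficient enantiofacial discrimination by the catalyst on a vinyl ketone held in the tether, slow turnover at the trisubstituted diene terminus, or acid-induced ionisation of the dienyl benzyl ether. Fallback (known chemistry), setting out from 11: the cycloaddition is run with an achiral promoter (Me2AlCl, CH2Cl2, low temperature, or simple warming in toluene), as is established for deca-1,7,9-trien-3-ones. The Z-bound tether should still enforce the cis fusion and the relative configuration, so racemic material is expected, that is 12 together with its mirror image (4aS,7R,8aR)-7-[(benzyloxy)methyl]-4a-methyl-3,4,4a,7,8,8a-hexahydronaphthalen-1(2H)-one F1. The enantiomers are separated by preparative chromatography on a chiral stationary phase, so that the absolute configuration comes from resolution instead of catalysis, and the route is rejoined at 12.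

Step 12. What may go wrong: conjugate addition of the enolate or of the amide base to the 2-substituted acrylate, or deprotonation at the allylic CH of the acrylate. Fallback, setting out from 16: the ketone is converted into the enol triflate before any acrylate exists. Treatment of 16 with PhNTf2 and KN(SiMe3)2 (2.2 equiv, the acetylide being reprotonated on work-up) should give (4aS,7R,8aR)-7-ethynyl-4a-methyl-3,4,4a,5,6,7,8,8a-octahydronaphthalen-1-yl trifluoromethanesulfonate F2. Stille coupling with Bu3SnCH2OH under the conditions of step 13 should give [(4aR,7R,8aR)-7-ethynyl-4a-methyl-3,4,4a,5,6,7,8,8a-octahydronaphthalen-1-yl]methanol F3. Hydromethoxycarbonylation of the alkyne under the conditions of step 11 then returns to the route at 19.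

Step 11. What may go wrong: loss of branched selectivity at a secondary-alkyl alkyne, or slow turnover because the ketone is tied up as its dimethyl ketal in acidic methanol. Fallback, setting out from 16: the C–Br and C–CO2Me bonds are made in separate, known steps. Bromoboration with B-bromo-9-BBN (CH2Cl2, 0 °C) should give the syn adduct (4aR,7R,8aR)-7-[(Z)-1-bromo-2-(9-borabicyclo[3.3.1]nonan-9-yl)ethenyl]-4a-methyloctahydronaphthalen-1(2H)-one F4. Protonolysis with acetic acid should give (4aR,7R,8aR)-7-(1-bromoethenyl)-4a-methyloctahydronaphthalen-1(2H)-one F5. Methoxycarbonylation of this alkenyl bromide (PdCl2(PPh3)2, CO, MeOH, Et3N, 60 °C) comes back to the route at 17.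

**Further compounds**
F1 | step 7 | (4aS,7R,8aR)-7-[(benzyloxy)methyl]-4a-methyl-3,4,4a,7,8,8a-hexahydronaphthalen-1(2H)-one | c1ccccc1COC[C@H]1C=C[C@]2(C)CCCC(=O)[C@@H]2C1
F2 | step 12 | (4aS,7R,8aR)-7-ethynyl-4a-methyl-3,4,4a,5,6,7,8,8a-octahydronaphthalen-1-yl trifluoromethanesulfonate | C#C[C@@H]1CC[C@@]2(C)CCC=C(OS(=O)(=O)C(F)(F)F)[C@@H]2C1
F3 | step 12 | [(4aR,7R,8aR)-7-ethynyl-4a-methyl-3,4,4a,5,6,7,8,8a-octahydronaphthalen-1-yl]methanol | C#C[C@@H]1CC[C@@]2(C)CCC=C(CO)[C@@H]2C1
F4 | step 11 | (4aR,7R,8aR)-7-[(Z)-1-bromo-2-(9-borabicyclo[3.3.1]nonan-9-yl)ethenyl]-4a-methyloctahydronaphthalen-1(2H)-one | Br/C(=C\B1C2CCCC1CCC2)[C@@H]1CC[C@@]2(C)CCCC(=O)[C@@H]2C1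
F5 | step 11 | (4aR,7R,8aR)-7-(1-bromoethenyl)-4a-methyloctahydronaphthalen-1(2H)-one | C=C(Br)[C@@H]1CC[C@@]2(C)CCCC(=O)[C@@H]2C1
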